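**Retrosynthetic overview**
- Target ⇐ ester demethylation/desilylation ⇐ C3 ketone reduction ⇐ ring A closed last by intramolecular aldol (C3–C4), after an intramolecular Michael lactonisation (C4–C5) of a C10 propionate onto the C5=C6–C7 enoate.
- Key fragment union: the C1–C10 bond, by carbonyl allylation of the ring B/C/D C10 ketone with an allyl-metal (allyl = C1–C3) from the β face.
- Ring B handles: C7 by carbonylation of the C6 enol triflate, C10=O by allylic oxidation; H-9β by reductive 1,3-transposition of the C12 enone tosylhydrazone.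
- Ring D: oxidative cycloalkenylation of the angular allyl group onto C13, then Markovnikov hydration to the 16-carbinol.
- Rings B/C and the C8 quaternary centre: proline-catalysed aldol of the triketone from the Michael addition of 2-allylcyclopentane-1,3-dione to methyl vinyl ketone. Ring order: B → C → D → lactone → A.

Assumption: gibberellane locants are used for all ring B/C/D intermediates (ring B = C5, C6, C8, C9, C10; ring C = C8, C9, C11–C14; ring D = C8, C13–C16; β = face of H-5, H-9 and the C15–C16 bridge; exo at C16 = side of C14), the about 90% ee of the proline step is raised to >99% ee by recrystallising the tosylhydrazone, and where epimers converge later (C4 in the lactone, C3 in the aldol) the major epimer is drawn.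

**Route**

Step 1
Reactants: 1 cyclopentane-1,3-dione; 2 allyl bromide (3-bromoprop-1-ene)
Product: 3 2-allylcyclopentane-1,3-dione
Conditions: NaOH (1.0 equiv), H2O, rt; acidify, crystallise
Reagents that add atoms: none
Why: Enolate alkylation of the soft 1,3-dione anion in water is C-selective and creates no stereocentre.

Step 2
Reactants: 3 2-allylcyclopentane-1,3-dione; 4 methyl vinyl ketone (but-3-en-2-one)
Product: 5 2-allyl-2-(3-oxobutyl)cyclopentane-1,3-dione
Conditions: H2O, AcOH (cat.), 70 °C
Reagents that add atoms: none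
Why: Intermolecular Michael addition of the acidic dione C–H to the enone joins the two fragments and gives an achiral triketone.

Step 3
Reactants: 5 2-allyl-2-(3-oxobutyl)cyclopentane-1,3-dione
Product: 7 (7aR)-7a-allyl-2,3,7,7a-tetrahydro-1H-indene-1,5(6H)-dione (allyl analogue of the (S)-Hajos–Parrish ketone in the same spatial sense; C7a = C8), via ketol 6 (not isolated)
Conditions: (S)-proline (30 mol %), DMF, rt, 72 h; then H2SO4 (cat.), 95 °C
Reagents that add atoms: none
Why: Hajos–Parrish–Eder–Sauer–Wiechert aldol: the proline enamine of the side-chain ketone attacks one of the two enantiotopic ring carbonyls through the acid-directed chair transition state, which fixes the C8 quaternary centre, and acid dehydration gives the enone.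

Step 4
Reactants: 7 allyl Hajos–Parrish enone
Product: 8 6β-hydroxy enone (7a-allyl-1-hydroxy-1,2,3,6,7,7a-hexahydro-5H-inden-5-one; OH cis to allyl)
Conditions: NaBH4 (0.3 equiv), EtOH, −20 °C
Reagents that add atoms: none
Why: Chemoselective 1,2-reduction of the saturated cyclopentanone over the conjugated ketone, with hydride entering anti to the angular allyl group.

Step 5
Reactants: 8 6β-hydroxy enone
Product: 9 6β-benzyloxy enone
Conditions: BnOC(=NH)CCl3, TfOH (5 mol %), CH2Cl2/cyclohexane, 0 °C → rt
Reagents that add atoms: benzyl 2,2,2-trichloroacetimidate, N=C(OCc1ccccc1)C(Cl)(Cl)Cl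
Why: Acid-catalysed imidate benzylation protects the alcohol without base, so the enone is not enolised; configuration unchanged.

Step 6
Reactants: 9 6β-benzyloxy enone
Product: 10 cross-conjugated TBS dienol ether (C12–OTBS; C12=C13 and C9=C11)
Conditions: LiN(i-Pr)2, THF, −78 °C; TBSCl, HMPA, −78 → 0 °C
Reagents that add atoms: tert-butyldimethylsilyl chloride, CC(C)(C)[Si](C)(C)Cl
Why: Kinetic α′-deprotonation of the enone and O-silylation place the nucleophilic enol carbon regiospecifically at C13.

Step 7
Reactants: 10 TBS dienol ether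
Product: 11 ring B/C/D dienone (6β-benzyloxy-12-oxo-9(11),16(17)-diene; C8–C15–C16(=CH2)–C13 bridge on the β face)
Conditions: Pd(OAc)2 (10 mol %), O2 (1 atm), DMSO, 45 °C
Reagents that add atoms: none
Why: Oxidative cycloalkenylation by divalent palladium (Kende/Saegusa type): C13 adds 5-exo to the palladium-bound allyl alkene and β-hydride elimination leaves the exocyclic methylene; the bridge can only close 1,3-diaxially from C8, so C8 dictates C13.

Step 8
Reactants: 11 ring B/C/D dienone
Product: 12 C12 tosylhydrazone of 11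
Conditions: TsNHNH2, EtOH, AcOH (cat.), 60 °C; recrystallise
Reagents that add atoms: p-toluenesulfonohydrazide, Cc1ccc(cc1)S(=O)(=O)NN
Why: Hydrazone condensation at the only ketone; the crystalline product also allows the enantiomeric upgrade.

Step 9
Reactants: 12 C12 tosylhydrazone
Product: 15 9β-H 11,16(17)-diene 6β-benzyl ether, via allylic tosylhydrazine 13 (not isolated), via allylic diazene 14 (not isolated)
Conditions: catecholborane, CHCl3, 0 °C; then NaOAc·3H2O, 60 °C
Reagents that add atoms: none
Why: Kabalka alkene-transposing hydrazone reduction: hydride enters C12 from the exo face (side of C14), so the derived diazene sits on the bridge face and delivers its hydrogen suprafacially to C9 in a retro-ene loss of N2, setting H-9β and removing the C12 oxygen.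

Step 10
Reactants: 15 9β-H diene
Product: 17 16-exo-hydroxy-16-methyl 11-ene 6β-benzyl ether, via organomercurial 16 (not isolated)
Conditions: Hg(OAc)2 (1.05 equiv), THF/H2O, 0 °C; then NaBH4, NaOH (3 M), 0 °C
Reagents that add atoms: water, O
Why: Oxymercuration–demercuration hydrates the 1,1-disubstituted alkene much faster than the cis-disubstituted ring alkene, and water attacks C16 from the exo face (as with 2-methylenenorbornane), giving the exo-OH/endo-CH3 carbinol of the target.

Step 11
Reactants: 17 tertiary alcohol benzyl ether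
Product: 18 6β,16-diol (saturated ring B/C/D tricycle)
Conditions: H2 (1 atm), Pd/C (10%), EtOH, rt
Reagents that add atoms: none
Why: Catalytic hydrogenation saturates C11=C12 (no new stereocentre) and hydrogenolysis removes the benzyl ether in the same operation.

Step 12
Reactants: 18 6β,16-diol
Product: 19 16-hydroxy 6-ketone
Conditions: Dess–Martin periodinane, NaHCO3, CH2Cl2, rt
Reagents that add atoms: none
Why: Dess–Martin oxidation converts the secondary alcohol into the ketone while the tertiary alcohol is inert.

Step 13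
Reactants: 19 16-hydroxy 6-ketone
Product: 20 16-O-triethylsilyl 6-ketone
Conditions: Et3SiOTf, 2,6-lutidine, CH2Cl2, −78 → 0 °C
Reagents that add atoms: triethylsilyl trifluoromethanesulfonate, CC[Si](CC)(CC)OS(=O)(=O)C(F)(F)F
Why: Silyl triflate silylation protects the hindered tertiary alcohol for the base, organometallic and oxidation steps that follow.

Step 14
Reactants: 20 16-O-TES 6-ketone
Product: 21 5-en-6-yl triflate
Conditions: KN(SiMe3)2, THF, −78 °C; PhNTf2, −78 → 0 °C
Reagents that add atoms: N-phenylbis(trifluoromethanesulfonimide), FC(F)(F)S(=O)(=O)N(c1ccccc1)S(=O)(=O)C(F)(F)F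
Why: Enol triflate formation is regiospecific because C8 is quaternary and only C5 can be deprotonated.

Step 15
Reactants: 21 enol triflate
Product: 22 methyl 5-ene-6-carboxylate (C7 methyl ester)
Conditions: Pd(OAc)2 (5 mol %), PPh3 (10 mol %), CO (1 atm), MeOH, Et3N, DMF, 60 °C
Reagents that add atoms: carbon monoxide, [C-]#[O+]; methanol, CO
Why: Palladium-catalysed methoxycarbonylation of the vinyl triflate (zerovalent palladium formed in situ) installs C7 as the conjugated ester.

Step 16
Reactants: 22 enoate
Product: 23 methyl 10-oxo-5-ene-6-carboxylate (ring B enone ester; H-9β)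
Conditions: Rh2(cap)4 (cap = caprolactamate, C6H10NO; 1 mol %), t-BuOOH (70% aq, 6 equiv), K2CO3 (0.5 equiv), CH2Cl2, rt
Reagents that add atoms: tert-butyl hydroperoxide, CC(C)(C)OO
Why: Radical allylic oxidation; C10 is the only allylic C–H position of the C5=C6 bond because C8 is quaternary.

Step 17
Reactants: 23 ring B enone ester; 24 allylmagnesium bromide (CH2=CHCH2MgBr)
Product: 25 10β-allyl-10α-hydroxy enoate
Conditions: THF, −78 °C; aq NH4Cl
Reagents that add atoms: none
Why: Carbonyl allylation (Grignard 1,2-addition) joins the C1–C3 fragment to the tricyclic ketone; the reagent attacks the convex β face anti to the α-oriented C11 on the adjacent C9, so the oxygen ends up α, and the low temperature spares the ester and H-9.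

Step 18
Reactants: 25 tertiary allylic alcohol; 26 propionyl chloride
Product: 27 10α-propionate
Conditions: LiN(SiMe3)2, THF, −78 °C; then 26, −78 → 0 °C
Reagents that add atoms: none
Why: O-acylation of the lithium alkoxide of the hindered tertiary alcohol; the lithium counter-ion and low temperature avoid an anionic oxy-Cope rearrangement of the 1,5-diene alkoxide.

Step 19
Reactants: 27 10α-propionate
Product: 28 19,10-lactone (4-methyl, 10β-allyl, 5β-H, 6β-CO2Me)
Conditions: KOt-Bu (0.3 equiv), t-BuOH/THF, 0 °C → rt
Reagents that add atoms: none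
Why: Intramolecular Michael addition (5-exo-trig) of the propionate enolate to C5 from the α face, to which it is tethered, gives the cis-fused γ-lactone with H-5β; under the alkoxide C6 equilibrates to the more stable 6β-ester and the C4 epimers converge later.

Step 20
Reactants: 28 allyl lactone
Product: 29 primary alcohol (10β-(3-hydroxypropyl) lactone)
Conditions: 9-BBN, THF, 0 °C → rt; then H2O2 (30%), NaOAc (3 M aq), 0 °C → rt
Reagents that add atoms: hydrogen peroxide, OO
Why: Anti-Markovnikov hydroboration–oxidation of the only alkene; the buffered oxidation spares lactone and ester.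

Step 21
Reactants: 29 primary alcohol
Product: 31 ring A aldol as the C3 epimer mixture (3α-OH drawn; the 3-epimer of the target as its 7-methyl ester 16-TES ether), via aldehyde 30 (not isolated)
Conditions: Dess–Martin periodinane, NaHCO3, CH2Cl2, rt; then NaOMe (0.2 equiv), MeOH, 0 °C → rt
Reagents that add atoms: none
Why: Dess–Martin oxidation then intramolecular aldol of the lactone enolate onto the C3 aldehyde closes ring A; the tether from C10 can only reach the C4 face on the C1 side, which fixes the C4 quaternary centre, while C3 forms as an equilibrium mixture.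

Step 22
Reactants: 31 C3 epimer mixture
Product: 32 3-oxo lactone (3-dehydro derivative of the target as its 7-methyl ester 16-TES ether)
Conditions: Dess–Martin periodinane, NaHCO3, CH2Cl2, rt
Reagents that add atoms: none
Why: Dess–Martin oxidation converges both C3 epimers on one ketone that cannot enolise towards the quaternary C4.

Step 23
Reactants: 32 3-oxo lactone
Product: 33 7-methyl ester 16-TES ether of the target (3β-OH)
Conditions: K[BH(s-Bu)3], THF, −78 °C; aq NH4Cl
Reagents that add atoms: none
Why: The bulky trialkylborohydride attacks the C3 ketone along the equatorial trajectory, avoiding the 1,3-diaxial H-1β and H-5β, to give the axial 3β-alcohol, and lactone and ester survive at −78 °C.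

Step 24
Reactants: 33 7-methyl ester 16-TES ether of the target
Product: 35 the target gibberellin (3β-hydroxy 19,10-lactone 7-carboxylic acid carrying the 16-exo-hydroxy-16-methyl ring D), via silyl ether acid 34 (not isolated)
Conditions: LiSCH2CH2CH3, HMPA, rt; then HCl (1 M), THF, rt
Reagents that add atoms: none
Why: SN2 demethylation by thiolate frees the hindered C7 acid without the aqueous alkali that would epimerise C3 by retro-aldol, and dilute acid then cleaves the tertiary silyl ether.

**Compound list**
1 | cyclopentane-1,3-dione | O=C1CCC(=O)C1 | starting material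
2 | allyl bromide | C=CCBr | starting material
3 | 2-allylcyclopentane-1,3-dione | C=CCC1C(=O)CCC1=O | intermediate
4 | methyl vinyl ketone | CC(=O)C=C | starting material
5 | 2-allyl-2-(3-oxobutyl)cyclopentane-1,3-dione | CC(=O)CCC1(CC=C)C(=O)CCC1=O | intermediate
6 | cis-fused ketol, 7a-allyl-3a-hydroxyhexahydro-1H-indene-1,5(4H)-dione, OH cis to allyl (not isolated) | C1[C@]2(O)CC(=O)CC[C@]2(CC=C)C(=O)C1 | intermediate
7 | (7aR)-7a-allyl-2,3,7,7a-tetrahydro-1H-indene-1,5(6H)-dione | C1C2=CC(=O)CC[C@]2(CC=C)C(=O)C1 | intermediate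
8 | 6β-hydroxy enone (OH cis to allyl) | C1C2=CC(=O)CC[C@]2(CC=C)[C@@H](O)C1 | intermediate
9 | 6β-benzyloxy enone | C1C2=CC(=O)CC[C@]2(CC=C)[C@@H](OCc2ccccc2)C1 | intermediate
10 | cross-conjugated TBS dienol ether of 9 | C1C2=CC(O[Si](C)(C)C(C)(C)C)=CC[C@]2(CC=C)[C@@H](OCc2ccccc2)C1 | intermediate
11 | ring B/C/D dienone, 6β-benzyloxy-12-oxo-9(11),16(17)-diene | C1C2=CC(=O)[C@@H]3C[C@]2(CC3=C)[C@@H](OCc2ccccc2)C1 | intermediate
12 | C12 tosylhydrazone of 11 | C1C2=CC(=NNS(=O)(=O)c3ccc(C)cc3)[C@@H]3C[C@]2(CC3=C)[C@@H](OCc2ccccc2)C1 | intermediate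
13 | 12β-(2-tosylhydrazinyl) 9(11)-ene (not isolated) | C1C2=C[C@@H](NNS(=O)(=O)c3ccc(C)cc3)[C@@H]3C[C@]2(CC3=C)[C@@H](OCc2ccccc2)C1 | intermediate
14 | 12β-diazenyl 9(11)-ene (not isolated) | C1C2=C[C@@H](N=N)[C@@H]3C[C@]2(CC3=C)[C@@H](OCc2ccccc2)C1 | intermediate
15 | 9β-H 11,16(17)-diene 6β-benzyl ether | C1[C@@H]2C=C[C@@H]3C[C@]2(CC3=C)[C@@H](OCc2ccccc2)C1 | intermediate
16 | 17-(acetoxymercurio) 16-exo-ol (not isolated) | C1[C@@H]2C=C[C@@H]3C[C@]2(C[C@@]3(C[Hg]OC(C)=O)O)[C@@H](OCc2ccccc2)C1 | intermediate
17 | 16-exo-hydroxy-16-methyl 11-ene 6β-benzyl ether | C1[C@@H]2C=C[C@@H]3C[C@]2(C[C@@]3(C)O)[C@@H](OCc2ccccc2)C1 | intermediate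
18 | 6β,16-diol | C1[C@@H]2CC[C@@H]3C[C@]2(C[C@@]3(C)O)[C@@H](O)C1 | intermediate
19 | 16-hydroxy 6-ketone | C1[C@@H]2CC[C@@H]3C[C@]2(C[C@@]3(C)O)C(=O)C1 | intermediate
20 | 16-O-TES 6-ketone | C1[C@@H]2CC[C@@H]3C[C@]2(C[C@@]3(C)O[Si](CC)(CC)CC)C(=O)C1 | intermediate
21 | 5-en-6-yl triflate | C1[C@@H]2CC[C@@H]3C[C@]2(C[C@@]3(C)O[Si](CC)(CC)CC)C(OS(=O)(=O)C(F)(F)F)=C1 | intermediate
22 | methyl 5-ene-6-carboxylate | C1[C@@H]2CC[C@@H]3C[C@]2(C[C@@]3(C)O[Si](CC)(CC)CC)C(C(=O)OC)=C1 | intermediate
23 | methyl 10-oxo-5-ene-6-carboxylate | O=C1[C@@H]2CC[C@@H]3C[C@]2(C[C@@]3(C)O[Si](CC)(CC)CC)C(C(=O)OC)=C1 | intermediate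
24 | allylmagnesium bromide | C=CC[Mg]Br | starting material
25 | 10β-allyl-10α-hydroxy enoate | O[C@]1(CC=C)[C@@H]2CC[C@@H]3C[C@]2(C[C@@]3(C)O[Si](CC)(CC)CC)C(C(=O)OC)=C1 | intermediate
26 | propionyl chloride | CCC(=O)Cl | starting material
27 | 10α-propionate of 25 | CCC(=O)O[C@]1(CC=C)[C@@H]2CC[C@@H]3C[C@]2(C[C@@]3(C)O[Si](CC)(CC)CC)C(C(=O)OC)=C1 | intermediate
28 | 19,10-lactone, 10β-allyl, 4-methyl (major C4 epimer), 6β-CO2Me | C[C@H]1C(=O)O[C@]2(CC=C)[C@@H]3CC[C@@H]4C[C@]3(C[C@@]4(C)O[Si](CC)(CC)CC)[C@@H](C(=O)OC)[C@@H]21 | intermediate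
29 | 10β-(3-hydroxypropyl) lactone | C[C@H]1C(=O)O[C@]2(CCCO)[C@@H]3CC[C@@H]4C[C@]3(C[C@@]4(C)O[Si](CC)(CC)CC)[C@@H](C(=O)OC)[C@@H]21 | intermediate
30 | 10β-(3-oxopropyl) lactone (not isolated) | C[C@H]1C(=O)O[C@]2(CCC=O)[C@@H]3CC[C@@H]4C[C@]3(C[C@@]4(C)O[Si](CC)(CC)CC)[C@@H](C(=O)OC)[C@@H]21 | intermediate
31 | 3-epimer of the target as its 7-methyl ester 16-TES ether (3α-OH, major aldol epimer; the 3β epimer is 33) | C[C@@]12C(=O)O[C@]3(CC[C@H]1O)[C@@H]1CC[C@@H]4C[C@]1(C[C@@]4(C)O[Si](CC)(CC)CC)[C@@H](C(=O)OC)[C@@H]32 | intermediate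
32 | 3-oxo (3-dehydro) derivative of the target as its 7-methyl ester 16-TES ether | C[C@@]12C(=O)O[C@]3(CCC1=O)[C@@H]1CC[C@@H]4C[C@]1(C[C@@]4(C)O[Si](CC)(CC)CC)[C@@H](C(=O)OC)[C@@H]32 | intermediate
33 | 7-methyl ester 16-TES ether of the target (3β-OH) | C[C@@]12C(=O)O[C@]3(CC[C@@H]1O)[C@@H]1CC[C@@H]4C[C@]1(C[C@@]4(C)O[Si](CC)(CC)CC)[C@@H](C(=O)OC)[C@@H]32 | intermediate
34 | 16-TES ether of the target, free 7-acid (not isolated) | C[C@@]12C(=O)O[C@]3(CC[C@@H]1O)[C@@H]1CC[C@@H]4C[C@]1(C[C@@]4(C)O[Si](CC)(CC)CC)[C@@H](C(=O)O)[C@@H]32 | intermediate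
35 | the target gibberellin (3β-hydroxy 19,10-lactone 7-carboxylic acid carrying the 16-exo-hydroxy-16-methyl ring D) | C[C@@]12C(=O)O[C@]3(CC[C@@H]1O)[C@@H]1CC[C@@H]4C[C@]1(C[C@@]4(C)O)[C@@H](C(=O)O)[C@@H]32 | target

**Step count and risks**

Total step count: 24. Longest linear sequence: 24 steps (1 → 35; compounds 2, 4, 24 and 26 enter as single fragments).

The three steps most likely to fail:

Step 7 (oxidative cycloalkenylation). The risk is Saegusa-type dehydrogenation or alkene isomerisation instead of ring closure. The fallback sets out from 9 and comes back at 11, and replaces alkene carbopalladation by a gold-catalysed enol ether–alkyne cyclisation. Ozonolysis of the allyl group of 9 (O3, CH2Cl2/MeOH, −78 °C; Me2S) gives the aldehyde F1. Homologation with the Ohira–Bestmann reagent (dimethyl (1-diazo-2-oxopropyl)phosphonate, K2CO3, MeOH) gives the propargyl enone F2. Kinetic silylation as in step 6 gives the silyl dienol ether F3. Ph3PAuCl/AgOTf (5 mol % each, CH2Cl2/MeOH, rt; monovalent gold) then closes C13 onto the alkyne 5-exo-dig (Conia-ene type) and delivers 11 directly.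

Step 16 (allylic oxidation at C10). The risk is low conversion of the electron-poor alkene or epimerisation at C9. The fallback sets out from 22 and comes back at 23, and replaces direct C–H oxidation by halogenation and oxygen transfer. Wohl–Ziegler bromination (NBS, AIBN cat., chlorobenzene, 80 °C) gives the allylic bromide F4. Kornblum–Ganem oxidation with N-methylmorpholine N-oxide (MeCN, rt) converts it into 23.

Step 23 (facial selectivity of the C3 reduction). The risk is that the equatorial 3α-alcohol predominates. The fallback sets out from 31 and comes back at 33, and replaces kinetic hydride delivery by thermodynamic equilibration. Treating the 3α-alcohol 31 with K2CO3 in MeOH/H2O sets up the retro-aldol/aldol equilibrium through aldehyde 30; 33 is separated by chromatography and 31 is recycled. This fallback makes no compound outside the list (F0).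

Further compounds
F1 | step 7 | 7a-(2-oxoethyl) analogue of 9 (6β-benzyloxy enone aldehyde) | C1C2=CC(=O)CC[C@]2(CC=O)[C@@H](OCc2ccccc2)C1
F2 | step 7 | 7a-propargyl analogue of 9 | C1C2=CC(=O)CC[C@]2(CC#C)[C@@H](OCc2ccccc2)C1
F3 | step 7 | cross-conjugated TBS dienol ether of F2 | C1C2=CC(O[Si](C)(C)C(C)(C)C)=CC[C@]2(CC#C)[C@@H](OCc2ccccc2)C1
F4 | step 16 | 10β-bromo derivative of 22 (major epimer) | Br[C@H]1[C@@H]2CC[C@@H]3C[C@]2(C[C@@]3(C)O[Si](CC)(CC)CC)C(C(=O)OC)=C1
F0 | step 23 | none | none
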